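An order in free catalyst or in coupling partner cannot be read from Monday's run: no earlier run changes either charge. What the curve does give, for the quick number requested, is the time at which the flask reaches the point asked about.

- Monday's: substrate 0.050 M; coupling partner 0.050 M; free catalyst 0.21 mM; the very flask that is asked about, followed so far
- flask: substrate 0.050 M; coupling partner 0.0500 M; free catalyst 0.21 mM

Monday's run (percent of the substrate charged): time / min: product / % = 0.417: 5.4; 1.00: 10.9; 2.00: 21.9; 5.00: 40.7

(readings scatter by 0.5 percentage points)

- apparent order in free catalyst when 30% of the substrate are converted (percent change of the rate of making product for one percent more free catalyst charged)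
- apparent order in coupling partner when 30% of the substrate are converted (percent change of the rate of making product for one percent more coupling partner charged)
- factor on the rate of making product when 30% of the substrate are converted if coupling partner is charged twice over

- the numbers in the tables scatter with a standard deviation of 0.5 percentage points
- no earlier run changes the charge of free catalyst; that part of a forecast is a guess
- no earlier run changes the charge of coupling partner; that part of a forecast is a guess

The readings at 2.00 min and 5.00 min bracket 30%, so the curve between them is replaced by its mean. This gives the clock, the reckoned time to 30% conversion:

mean rate = 0.00313 M min⁻¹

clock = 3.29 min

The curve bends, so the span before gives a second mean: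

earlier mean rate = 0.00550 M min⁻¹

earlier time = 2.74 min

That earlier mean is faster than the first, and the error of the mean therefore spans 0.550 min.

An order compares flasks at equal conversion, not at equal time. If the rate at fixed conversion goes with the free catalyst charge, and a first-order loss also runs by the clock, more catalyst shortens the clock in proportion, and:

order in free catalyst = 1 + loss constant × clock

Monday's curve gives no loss constant, so this reckoning commits to an order of 1 plus an open excess.

The forecast gives 1 in free catalyst, 1.3 in coupling partner and a factor of 2.25 on doubling, and calls the dependence on coupling partner “partly a guess”.

The simulation gives 1.5 in free catalyst and 1.8 in coupling partner, both higher than the forecast , and a factor of 2.28 on doubling.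

    substrate + free catalyst → catalyst intermediate A (k = 47000 M⁻¹ min⁻¹)
    coupling partner + catalyst intermediate B ⇌ catalyst intermediate C (K = 49.0 M⁻¹, k = 1400 M⁻¹ min⁻¹)
    catalyst intermediate A ⇌ catalyst intermediate B (K = 2.30, k = 110 min⁻¹)
    catalyst intermediate C → free catalyst + product (k = 820 min⁻¹)
    coupling partner → decomposed reagent (k = 0.140 min⁻¹)

The flask reaches 30% at 3.02 min, earlier than the clock of 3.29 min and later than the earlier time of 2.74 min, while the coupling partner also decays with time. With the loss constant 0.14 min⁻¹, the flask's own time of 3.02 min gives an order of 1.42. The simulated run without the path to decomposed reagent has an order in free catalyst of 1.0 against 1.5, so this path accounts for part of the excess. Without it, the rate at that conversion stands at 1.50 times the actual one.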